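**Plan**

1. Retrosynthesis (daucane numbering: C1 = methyl-bearing ring-fusion carbon, C2 = acetoxy carbon, C4 = carbinol carbon, C5 = ring-fusion CH, C6 = aroyloxy carbon, C8/C9 = epoxide carbons, C10 = CH2 on C1): remove the C2 acetate, the C6 vanillate and the epoxide oxygen, then cut C1–C10 and C6–C7.
2. Enabling feature: in the seven-membered ring (C1, C5–C10) the C6 oxygen and the C8–C9 epoxide flank C7. Read back as C5=C6 and C8=C9 this is a cyclohepta-1,4-diene, the product pattern of a cis-divinylcyclopropane Cope rearrangement, with quaternary C1 as one terminus.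
3. Forward: the cyclopentane ring is built first from (R)-4-silyloxycyclopentenone (methyl, iodide, isopropyl, vinyl). A rhodium-carbenoid cyclopropanation/Cope cascade with a vinyldiazoacetate closes the seven-membered ring last. Hydroboration, ester-to-methyl reduction, epoxidation and the two acylations finish the target.
4. Stereochemistry: C2 comes from the starting enone and relays to C4 (isopropyl adds anti). The C2/C4 silyloxy groups and the chiral rhodium catalyst fix C1. Syn hydroboration sets C5 and C6, C6–OH directs the epoxide, and C2 is finally inverted by oxidation and C4–OH-directed reduction.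

Key step: step 7

Remark: in the names, syn and anti mean the same and the opposite ring face as the C1 methyl group; the sense of induction of Rh2(S-DOSP)4 in step 7 is taken from the usual model for donor/acceptor carbenoids, and the antipodal catalyst would be used if it proved otherwise.

**Route**

Step 1
Reactants: 1 (R)-4-(tert-butyldimethylsilyloxy)cyclopent-2-en-1-one
Product: 3 (R)-4-(tert-butyldimethylsilyloxy)-3-methylcyclopent-2-en-1-one, via trimethylsilyl enol ether 2 (not isolated)
Conditions: MeMgBr, CuBr·SMe2 (10 mol %), Me3SiCl, THF, −78 °C; then Pd(OAc)2 (10 mol %), O2 (1 atm), DMSO, 23 °C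
Reagents that add atoms: methylmagnesium bromide, C[Mg]Br; chlorotrimethylsilane, C[Si](C)(C)Cl (stays in intermediate 2 only)
Why: Copper-catalysed conjugate addition (trans to the silyloxy group, trapped as silyl enol ether 2) followed by Saegusa–Ito dehydrogenation should re-form the enone with the methyl group on the β-carbon, the temporary stereocentre being erased and C2 carried over from 1.

Step 2
Reactants: 3 (R)-4-(tert-butyldimethylsilyloxy)-3-methylcyclopent-2-en-1-one
Product: 4 (R)-4-(tert-butyldimethylsilyloxy)-2-iodo-3-methylcyclopent-2-en-1-one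
Conditions: I2, pyridine, CH2Cl2, 0 → 23 °C
Reagents that add atoms: iodine, II
Why: α-Iodination of the enone by the pyridine-mediated addition–iodination–elimination sequence is general for 3-substituted cyclopentenones and creates no stereocentre.

Step 3
Reactants: 4 (R)-4-(tert-butyldimethylsilyloxy)-2-iodo-3-methylcyclopent-2-en-1-one
Product: 5 (1R,4R)-4-(tert-butyldimethylsilyloxy)-2-iodo-3-methyl-1-(propan-2-yl)cyclopent-2-en-1-ol (isopropyl trans to the silyloxy group)
Conditions: i-PrMgCl, CeCl3, THF, −78 °C
Reagents that add atoms: isopropylmagnesium chloride, CC(C)[Mg]Cl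
Why: The organocerium reagent should add 1,2 to the hindered, enolisable ketone without reduction or iodine–metal exchange, from the face anti to the C2 silyloxy group, which sets C4 (OH cis to the silyloxy group, isopropyl trans).

Step 4
Reactants: 5 (1R,4R)-4-(tert-butyldimethylsilyloxy)-2-iodo-3-methyl-1-(propan-2-yl)cyclopent-2-en-1-ol
Product: 6 trimethylsilyl ether of 5
Conditions: Me3SiOTf, Et3N, CH2Cl2, −78 → 0 °C
Reagents that add atoms: trimethylsilyl trifluoromethanesulfonate, C[Si](C)(C)OS(=O)(=O)C(F)(F)F
Why: Silyl triflate silylation masks the tertiary allylic O–H bond, which would otherwise react with the rhodium carbenoid of step 7 (O–H insertion or oxonium ylide rearrangement).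

Step 5
Reactants: 6 trimethylsilyl ether of 5
Product: 7 [(1R,4R)-4-(tert-butyldimethylsilyloxy)-2-ethenyl-3-methyl-1-(propan-2-yl)cyclopent-2-en-1-yl]oxytrimethylsilane
Conditions: tributyl(vinyl)stannane, Pd(PPh3)4 (5 mol %), CuI (copper iodide, 10 mol %), DMF, 60 °C
Reagents that add atoms: tributyl(vinyl)stannane, C=C[Sn](CCCC)(CCCC)CCCC
Why: Stille cross-coupling, accelerated by the copper co-catalyst for the hindered tetrasubstituted vinyl iodide, installs the vinyl group (C6, C7) and gives the 1,3-diene with both stereocentres untouched.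

Step 6
Reactants: 8 methyl but-3-enoate
Product: 9 methyl 2-diazobut-3-enoate
Conditions: 4-acetamidobenzenesulfonyl azide, DBU, MeCN, 0 °C
Reagents that add atoms: 4-acetamidobenzenesulfonyl azide, CC(=O)Nc1ccc(cc1)S(=O)(=O)N=[N+]=[N-]
Why: Regitz diazo transfer to the DBU-generated dienolate takes place at the α-carbon and gives the vinyldiazoacetate, which is used cold and without delay.

Step 7
Reactants: 7 [(1R,4R)-4-(tert-butyldimethylsilyloxy)-2-ethenyl-3-methyl-1-(propan-2-yl)cyclopent-2-en-1-yl]oxytrimethylsilane; 9 methyl 2-diazobut-3-enoate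
Product: 11 methyl 2-(tert-butyldimethylsilyloxy)-4-(trimethylsilyloxy)dauca-5,8-dien-14-oate (both silyloxy groups syn), via cis-divinylcyclopropane 10 (not isolated)
Conditions: Rh2(S-DOSP)4 (2 mol %), hexanes, −40 → 23 °C, slow addition of 9; then toluene, 90 °C
Reagents that add atoms: none
Why: The rhodium-bound vinylcarbene from 9 adds to the terminal vinyl group of 7 (the tetrasubstituted ring double bond is inert) in a concerted, asynchronous cyclopropanation that places the carbene vinyl group cis to the cyclopentenyl group, giving cis-divinylcyclopropane 10. On warming, 10 undergoes a [3,3]-sigmatropic (Cope) rearrangement through a boat transition state in which C10 bonds to C1 while the cyclopropane C6–C8 bond breaks; this ring expansion closes the seven-membered ring and leaves the C5=C6 and C8=C9 double bonds, so the whole is a formal (4+3) cycloaddition. The closest known reaction type is the tandem cyclopropanation/Cope rearrangement of vinyldiazoacetates with 1,3-dienes under chiral dirhodium tetracarboxylate catalysis, including cases that form a methyl-bearing quaternary ring-fusion carbon. The new quaternary centre C1 is set by chirality transfer from the catalyst-controlled cyclopropane configuration through the boat geometry, and the C2 and C4 silyloxy groups both lie on the face that ends up carrying the C1 methyl group, so catalyst and substrate should reinforce each other in adding C10 anti to them. The step needs cyclopropanation of the vinyl group and not vinylogous attack or C–H insertion (hydrocarbon solvent, prolinate catalyst, reactive diene), and it needs the cis-cyclopropane; the C1 methyl group points inward in the boat, hence the heating.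

Step 8
Reactants: 11 methyl 2-(tert-butyldimethylsilyloxy)-4-(trimethylsilyloxy)dauca-5,8-dien-14-oate
Product: 13 methyl 6-hydroxy-2-(tert-butyldimethylsilyloxy)-4-(trimethylsilyloxy)dauc-8-en-14-oate (5-H and 6-OH anti; trans ring fusion), via alkylborane 12 (not isolated)
Conditions: BH3·THF, THF, 0 → 23 °C; then NaBO3·4H2O, H2O, 23 °C
Reagents that add atoms: borane–tetrahydrofuran, B.C1CCOC1 (boron stays in intermediate 12 only); sodium perborate, [Na+].[O-]OB=O
Why: In this hydroboration–oxidation borane should add only to the electron-rich C5=C6 bond (the C8=C9 enoate is deactivated), with boron on the less substituted C6 and syn delivery of H and B from the face anti to the C1 methyl and the two silyloxy groups, which sets C5 and C6 together, and the perborate oxidation proceeds with retention.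

Step 9
Reactants: 13 methyl 6-hydroxy-2-(tert-butyldimethylsilyloxy)-4-(trimethylsilyloxy)dauc-8-en-14-oate
Product: 15 2-(tert-butyldimethylsilyloxy)dauc-8-ene-4,6,14-triol, via trimethylsilyl-protected diol 14 (not isolated)
Conditions: i-Bu2AlH, CH2Cl2, −78 °C; then aq. HCl (1 M), THF, 0 °C
Reagents that add atoms: none
Why: i-Bu2AlH reduces the enoate 1,2 to the primary allylic alcohol, and the acidic work-up cleaves the labile tertiary trimethylsilyl ether while the secondary TBS ether stays.

Step 10
Reactants: 15 2-(tert-butyldimethylsilyloxy)dauc-8-ene-4,6,14-triol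
Product: 17 2-(tert-butyldimethylsilyloxy)dauc-8-ene-4,6-diol, via allylic mesylate 16 (not isolated)
Conditions: MeSO2Cl, Et3N, CH2Cl2, −40 °C; then LiEt3BH, THF, −40 → 0 °C
Reagents that add atoms: methanesulfonyl chloride, CS(=O)(=O)Cl (stays in intermediate 16 only)
Why: The primary allylic alcohol is sulfonylated much faster than the hindered secondary and tertiary alcohols, and SN2 hydride displacement of the primary allylic mesylate by LiEt3BH (no transposition) gives the C8 methyl group.

Step 11
Reactants: 17 2-(tert-butyldimethylsilyloxy)dauc-8-ene-4,6-diol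
Product: 18 8,9-epoxy-2-(tert-butyldimethylsilyloxy)daucane-4,6-diol (epoxide oxygen anti)
Conditions: VO(acac)2 (5 mol %), t-BuOOH, CH2Cl2, 0 → 23 °C
Reagents that add atoms: tert-butyl hydroperoxide, CC(C)(C)OO
Why: In this vanadium-catalysed hydroxyl-directed epoxidation the homoallylic C6 hydroxyl binds the vanadium peroxide and delivers oxygen to the C8=C9 face on its own side, which sets C8 and C9.

Step 12
Reactants: 18 8,9-epoxy-2-(tert-butyldimethylsilyloxy)daucane-4,6-diol; 19 4-(benzyloxy)-3-methoxybenzoic acid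
Product: 20 6-O-(4-benzyloxy-3-methoxybenzoyl) ester of 18
Conditions: EDC·HCl, DMAP, CH2Cl2, 23–40 °C
Reagents that add atoms: none
Why: Steglich esterification acylates the only free secondary alcohol (C6), the tertiary C4 hydroxyl being too hindered to react.

Step 13
Reactants: 20 6-O-(4-benzyloxy-3-methoxybenzoyl) ester of 18
Product: 21 2-hydroxy compound (2-OH syn), 8,9-epoxy-6-(4-benzyloxy-3-methoxybenzoyloxy)daucane-2,4-diol
Conditions: Bu4NF, AcOH, THF, 23 → 40 °C
Reagents that add atoms: none
Why: Fluoride cleaves the secondary TBS ether, and the acetic acid buffer keeps the esters and the epoxide intact.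

Step 14
Reactants: 21 8,9-epoxy-6-(4-benzyloxy-3-methoxybenzoyloxy)daucane-2,4-diol (2-OH syn)
Product: 22 8,9-epoxy-6-(4-benzyloxy-3-methoxybenzoyloxy)-4-hydroxydaucan-2-one
Conditions: Dess–Martin periodinane, NaHCO3, CH2Cl2, 0 → 23 °C
Reagents that add atoms: none
Why: Dess–Martin oxidation converts the secondary C2 alcohol into the ketone under buffered conditions; the tertiary alcohol cannot be oxidised.

Step 15
Reactants: 22 8,9-epoxy-6-(4-benzyloxy-3-methoxybenzoyloxy)-4-hydroxydaucan-2-one
Product: 23 8,9-epoxy-6-(4-benzyloxy-3-methoxybenzoyloxy)daucane-2,4-diol (2-OH anti)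
Conditions: Me4NBH(OAc)3, AcOH/MeCN, −30 °C
Reagents that add atoms: none
Why: In this Evans–Saksena reduction the tertiary C4 hydroxyl exchanges onto boron and delivers hydride to the C2 ketone from its own (syn) face, which gives the anti-1,3-diol and so inverts C2 relative to 21.

Step 16
Reactants: 23 8,9-epoxy-6-(4-benzyloxy-3-methoxybenzoyloxy)daucane-2,4-diol (2-OH anti)
Product: 24 2-acetate of 23
Conditions: Ac2O, DMAP (cat.), pyridine, CH2Cl2, 0 °C
Reagents that add atoms: acetic anhydride, CC(=O)OC(C)=O
Why: DMAP-catalysed acetylation takes the secondary C2 alcohol; the tertiary C4 alcohol is not acylated at 0 °C.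

Step 17
Reactants: 24 2-acetate of 23
Product: 25 CNP0241679.3
Conditions: H2 (1 atm), Pd/C, EtOAc, 23 °C
Reagents that add atoms: none
Why: Hydrogenolysis of the benzyl aryl ether over Pd/C under neutral conditions frees the phenol without affecting the esters or the non-benzylic trisubstituted epoxide.

**Compound list**

1 | (R)-4-(tert-butyldimethylsilyloxy)cyclopent-2-en-1-one | C1=CC(=O)C[C@H]1O[Si](C)(C)C(C)(C)C | starting material
2 | trans-4-(tert-butyldimethylsilyloxy)-3-methyl-1-(trimethylsilyloxy)cyclopent-1-ene (4R) | C[C@@H]1C=C(O[Si](C)(C)C)C[C@H]1O[Si](C)(C)C(C)(C)C | intermediate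
3 | (R)-4-(tert-butyldimethylsilyloxy)-3-methylcyclopent-2-en-1-one | CC1=CC(=O)C[C@H]1O[Si](C)(C)C(C)(C)C | intermediate
4 | (R)-4-(tert-butyldimethylsilyloxy)-2-iodo-3-methylcyclopent-2-en-1-one | CC1=C(I)C(=O)C[C@H]1O[Si](C)(C)C(C)(C)C | intermediate
5 | (1R,4R)-4-(tert-butyldimethylsilyloxy)-2-iodo-3-methyl-1-(propan-2-yl)cyclopent-2-en-1-ol | CC1=C(I)[C@](O)(C(C)C)C[C@H]1O[Si](C)(C)C(C)(C)C | intermediate
6 | trimethylsilyl ether of 5 | CC1=C(I)[C@](O[Si](C)(C)C)(C(C)C)C[C@H]1O[Si](C)(C)C(C)(C)C | intermediate
7 | [(1R,4R)-4-(tert-butyldimethylsilyloxy)-2-ethenyl-3-methyl-1-(propan-2-yl)cyclopent-2-en-1-yl]oxytrimethylsilane | CC1=C(C=C)[C@](O[Si](C)(C)C)(C(C)C)C[C@H]1O[Si](C)(C)C(C)(C)C | intermediate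
8 | methyl but-3-enoate | C=CCC(=O)OC | starting material
9 | methyl 2-diazobut-3-enoate | C=CC(=[N+]=[N-])C(=O)OC | intermediate
10 | methyl 1-ethenyl-2-(cyclopentenyl)cyclopropane-1-carboxylate from 7 and 9 (ethenyl cis to the cyclopentenyl group) | CC1=C([C@@H]2C[C@@]2(C=C)C(=O)OC)[C@](O[Si](C)(C)C)(C(C)C)C[C@H]1O[Si](C)(C)C(C)(C)C | intermediate
11 | methyl 2-(tert-butyldimethylsilyloxy)-4-(trimethylsilyloxy)dauca-5,8-dien-14-oate (silyloxy groups syn) | COC(=O)C1=CC[C@@]2(C)[C@H](O[Si](C)(C)C(C)(C)C)C[C@@](O[Si](C)(C)C)(C(C)C)C2=CC1 | intermediate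
12 | 6-boryl compound from hydroboration of 11 (B and 5-H anti) | B[C@H]1CC(C(=O)OC)=CC[C@@]2(C)[C@H](O[Si](C)(C)C(C)(C)C)C[C@@](O[Si](C)(C)C)(C(C)C)[C@H]12 | intermediate
13 | methyl 6-hydroxy-2-(tert-butyldimethylsilyloxy)-4-(trimethylsilyloxy)dauc-8-en-14-oate (6-OH and 5-H anti) | O[C@H]1CC(C(=O)OC)=CC[C@@]2(C)[C@H](O[Si](C)(C)C(C)(C)C)C[C@@](O[Si](C)(C)C)(C(C)C)[C@H]12 | intermediate
14 | 2-(tert-butyldimethylsilyloxy)-4-(trimethylsilyloxy)dauc-8-ene-6,14-diol | O[C@H]1CC(CO)=CC[C@@]2(C)[C@H](O[Si](C)(C)C(C)(C)C)C[C@@](O[Si](C)(C)C)(C(C)C)[C@H]12 | intermediate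
15 | 2-(tert-butyldimethylsilyloxy)dauc-8-ene-4,6,14-triol | O[C@H]1CC(CO)=CC[C@@]2(C)[C@H](O[Si](C)(C)C(C)(C)C)C[C@@](O)(C(C)C)[C@H]12 | intermediate
16 | 14-methanesulfonate of 15 | O[C@H]1CC(COS(C)(=O)=O)=CC[C@@]2(C)[C@H](O[Si](C)(C)C(C)(C)C)C[C@@](O)(C(C)C)[C@H]12 | intermediate
17 | 2-(tert-butyldimethylsilyloxy)dauc-8-ene-4,6-diol (4-OH syn, 6-OH anti, 2-O syn) | O[C@H]1CC(C)=CC[C@@]2(C)[C@H](O[Si](C)(C)C(C)(C)C)C[C@@](O)(C(C)C)[C@H]12 | intermediate
18 | 8,9-epoxy-2-(tert-butyldimethylsilyloxy)daucane-4,6-diol (epoxide anti) | O[C@H]1C[C@@]2(C)O[C@H]2C[C@@]2(C)[C@H](O[Si](C)(C)C(C)(C)C)C[C@@](O)(C(C)C)[C@H]12 | intermediate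
19 | 4-(benzyloxy)-3-methoxybenzoic acid | COc1cc(C(=O)O)ccc1OCc1ccccc1 | starting material
20 | 6-O-(4-benzyloxy-3-methoxybenzoyl) ester of 18 | COc1cc(C(=O)O[C@H]2C[C@@]3(C)O[C@H]3C[C@@]3(C)[C@H](O[Si](C)(C)C(C)(C)C)C[C@@](O)(C(C)C)[C@H]23)ccc1OCc1ccccc1 | intermediate
21 | 8,9-epoxy-6-(4-benzyloxy-3-methoxybenzoyloxy)daucane-2,4-diol (2-OH syn) | COc1cc(C(=O)O[C@H]2C[C@@]3(C)O[C@H]3C[C@@]3(C)[C@H](O)C[C@@](O)(C(C)C)[C@H]23)ccc1OCc1ccccc1 | intermediate
22 | 8,9-epoxy-6-(4-benzyloxy-3-methoxybenzoyloxy)-4-hydroxydaucan-2-one | COc1cc(C(=O)O[C@H]2C[C@@]3(C)O[C@H]3C[C@@]3(C)C(=O)C[C@@](O)(C(C)C)[C@H]23)ccc1OCc1ccccc1 | intermediate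
23 | 8,9-epoxy-6-(4-benzyloxy-3-methoxybenzoyloxy)daucane-2,4-diol (2-OH anti) | COc1cc(C(=O)O[C@H]2C[C@@]3(C)O[C@H]3C[C@@]3(C)[C@@H](O)C[C@@](O)(C(C)C)[C@H]23)ccc1OCc1ccccc1 | intermediate
24 | 2-acetate of 23 | COc1cc(C(=O)O[C@H]2C[C@@]3(C)O[C@H]3C[C@@]3(C)[C@@H](OC(C)=O)C[C@@](O)(C(C)C)[C@H]23)ccc1OCc1ccccc1 | intermediate
25 | CNP0241679.3 | COc1cc(C(=O)O[C@H]2C[C@@]3(C)O[C@H]3C[C@@]3(C)[C@@H](OC(C)=O)C[C@@](O)(C(C)C)[C@H]23)ccc1O | target

**Count and risks**

Total step count: 17. Longest linear sequence: 16 (steps 1–5 and 7–17; step 6 makes the diazo partner).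

Steps most likely to fail:

Step 8. The borane may approach C5=C6 from the methyl-bearing face (the anti face also carries the isopropyl group), or add so slowly to the hindered double bond that the enoate is reduced. The fallback sets out from 3 and returns at 17; it fixes the ring fusion on the monocyclic ketone and closes the ring by metathesis. Copper-catalysed conjugate addition of allylmagnesium bromide to 3 in the presence of Me3SiCl, anti to the silyloxy group, gives silyl enol ether F1. A Mukaiyama aldol reaction (Me3SiOTf catalysis) with 3-methylbut-3-enal F2, made from commercial 3-methylbut-3-en-1-ol by Dess–Martin oxidation and used at once, gives β-silyloxy ketone F3; the aldehyde should add anti to the larger allyl group, and C5 can still be equilibrated through the C4 ketone at this stage. Isopropylcerium addition anti to the C5 side chain gives carbinol F4. Ring-closing metathesis with the second-generation Grubbs catalyst closes the seven-membered ring at C8=C9 to give silyl ether F5. K2CO3 in MeOH frees the C6 alcohol to give diol F6, Dess–Martin oxidation gives ketone F7, and Me4NBH(OAc)3 reduction directed by the C4 hydroxyl returns to 17.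

Step 7. Carbene transfer to the hindered chiral diene may show poor facial control, or be diverted to vinylogous attack at the carbenoid terminus or to C–H insertion next to the silyl ethers. The fallback sets out from 6 and returns at 11; it moves the asymmetric cyclopropanation onto a simple alkene. Commercial vinylboronic acid pinacol ester is cyclopropanated with 9 and Rh2(S-DOSP)4 to give cyclopropyl boronate F8 (ethenyl cis to boron). Suzuki–Miyaura coupling of F8 with vinyl iodide 6 (Pd(OAc)2, SPhos, K3PO4, toluene/H2O), with retention at the cyclopropyl carbon, gives the same divinylcyclopropane 10, which rearranges on heating to 11.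

Step 3. The secondary organometal may reduce the ketone by β-hydride transfer, enolise it, or undergo iodine–metal exchange instead of 1,2-addition. The fallback sets out from 4 and returns at 5. Isopropenylmagnesium bromide with CeCl3, which has no β-hydrogen to transfer, adds anti to the silyloxy group to give isopropenyl carbinol F9. Diimide (from 2-nitrobenzenesulfonyl hydrazide and Et3N) then reduces the 1,1-disubstituted alkene chemoselectively in the presence of the tetrasubstituted vinyl iodide to give 5.

**Further compounds**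

F1 | step 8 | tert-butyldimethylsilyl/trimethylsilyl bis-ether from conjugate allylation of 3 (allyl trans to the silyloxy group) | C=CC[C@]1(C)C=C(O[Si](C)(C)C)C[C@H]1O[Si](C)(C)C(C)(C)C
F2 | step 8 | 3-methylbut-3-enal | CC(=C)CC=O
F3 | step 8 | 3-allyl-4-(tert-butyldimethylsilyloxy)-3-methyl-2-[3-methyl-1-(trimethylsilyloxy)but-3-enyl]cyclopentan-1-one (side chain trans to allyl; carbinol carbon not fixed) | O=C1C[C@@H](O[Si](C)(C)C(C)(C)C)[C@](C)(CC=C)[C@H]1C(O[Si](C)(C)C)CC(C)=C
F4 | step 8 | isopropyl carbinol from F3 (isopropyl anti to the side chain) | CC(C)[C@]1(O)C[C@@H](O[Si](C)(C)C(C)(C)C)[C@](C)(CC=C)[C@H]1C(O[Si](C)(C)C)CC(C)=C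
F5 | step 8 | 2-(tert-butyldimethylsilyloxy)-6-(trimethylsilyloxy)dauc-8-en-4-ol | C[Si](C)(C)OC1CC(C)=CC[C@@]2(C)[C@H](O[Si](C)(C)C(C)(C)C)C[C@@](O)(C(C)C)[C@H]12
F6 | step 8 | 2-(tert-butyldimethylsilyloxy)dauc-8-ene-4,6-diol, both C6 epimers | OC1CC(C)=CC[C@@]2(C)[C@H](O[Si](C)(C)C(C)(C)C)C[C@@](O)(C(C)C)[C@H]12
F7 | step 8 | 2-(tert-butyldimethylsilyloxy)-4-hydroxydauc-8-en-6-one (trans ring fusion) | O=C1CC(C)=CC[C@@]2(C)[C@H](O[Si](C)(C)C(C)(C)C)C[C@@](O)(C(C)C)[C@H]12
F8 | step 7 | methyl 1-ethenyl-2-(4,4,5,5-tetramethyl-1,3,2-dioxaborolan-2-yl)cyclopropane-1-carboxylate (ethenyl cis to boron) | CC1(C)OB(OC1(C)C)[C@@H]1C[C@@]1(C=C)C(=O)OC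
F9 | step 3 | (1R,4R)-4-(tert-butyldimethylsilyloxy)-2-iodo-3-methyl-1-(prop-1-en-2-yl)cyclopent-2-en-1-ol | CC1=C(I)[C@](O)(C(C)=C)C[C@H]1O[Si](C)(C)C(C)(C)C
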